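**Plan**

- Retrosynthesis: (i) cut the OCH2–CH2Ar carbon–carbon bond into an acyloxymethyl radical (from carboxymethyl ester 16, by loss of CO2) and p-quinone methide 20; (ii) open the dihydropyran at O1–C6 and remove the C6 formyl carbon (acyl-lactone rearrangement) back to δ-lactone 10; (iii) re-join the two acetate arms on C4 into a cyclopentene; (iv) cut C2–C3 as an aldol.
- Enabling feature: in the catechol ring the oxygen on C4 is para to ring carbon C1, which carries the side chain. The benzylic carbon can therefore be offered as the exocyclic CH2 of 2-hydroxy-4-methylidenecyclohexa-2,5-dienone; radical attack there re-creates the benzene ring and frees the catechol without protecting groups.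
- Forward: aldol (C2–C3) → aldehyde masked as dimethyl acetal → ozonolysis to a C4 bis-acetate and lactonisation (δ-lactone ring) → C-formylation and acyl-lactone rearrangement (dihydropyran ring) → selective saponification, carboxymethyl ester, unmasking → decarboxylative radical 1,6-addition that joins the halves (the arene ring arises last).
- Stereochemistry: C2 and C3 come from the (R)-4-benzyloxazolidinone-controlled syn-aldol; C4 comes from equilibrating lactonisation between two diastereotopic ester arms. Nothing is set after step 5, and the 2,3-trans-3,4-trans array is expected to be the thermodynamic one.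

Key step: step 12

Remark: 2-(cyclopent-3-en-1-yl)acetic acid (1) is taken to be a catalogue compound.

**Step 1**
Reactants: 1 2-(cyclopent-3-en-1-yl)acetic acid; 2 (R)-4-benzyloxazolidin-2-one
Product: 3 (R)-4-benzyl-3-[2-(cyclopent-3-en-1-yl)acetyl]oxazolidin-2-one
Conditions: PivCl, Et3N, THF, −20 °C; then 2, LiCl, −20 °C → rt
Reagents that add atoms: none
Why: N-acylation of the oxazolidinone through the mixed pivalic anhydride, whose less hindered acyl carbon is attacked by the lithium-activated carbamate nitrogen.

**Step 2**
Reactants: 3 (R)-4-benzyl-3-[2-(cyclopent-3-en-1-yl)acetyl]oxazolidin-2-one; 4 acetaldehyde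
Product: 5 (R)-4-benzyl-3-[(2R,3S)-2-(cyclopent-3-en-1-yl)-3-hydroxybutanoyl]oxazolidin-2-one
Conditions: Bu2BOTf, iPr2NEt, CH2Cl2, −78 → 0 °C; 4, −78 → 0 °C; then H2O2, pH 7 buffer, MeOH, 0 °C
Reagents that add atoms: none
Why: Evans syn-aldol reaction, in which the (Z)-boron enolate reacts through a Zimmerman–Traxler chair on the face away from the benzyl group and so sets the carbinol carbon (later C2, S) and the α-carbon (later C3) in the syn relation that becomes 2,3-trans in the ring.

**Step 3**
Reactants: 5 (R)-4-benzyl-3-[(2R,3S)-2-(cyclopent-3-en-1-yl)-3-hydroxybutanoyl]oxazolidin-2-one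
Product: 6 (2S,3S)-2-(cyclopent-3-en-1-yl)butane-1,3-diol
Conditions: LiBH4, MeOH (1 equiv), THF, 0 °C
Reagents that add atoms: none
Why: Reductive cleavage of the N-acyl oxazolidinone by borohydride gives the primary alcohol without touching the alkene or either stereocentre and returns the auxiliary.

**Step 4**
Reactants: 6 (2S,3S)-2-(cyclopent-3-en-1-yl)butane-1,3-diol
Product: 8 (2S,3R)-3-(cyclopent-3-en-1-yl)-4,4-dimethoxybutan-2-ol, via hydroxy aldehyde 7 (not isolated)
Conditions: TEMPO (10 mol%), PhI(OAc)2, CH2Cl2, rt; then HC(OMe)3, PPTS (cat.), MeOH, rt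
Reagents that add atoms: trimethyl orthoformate, COC(OC)OC
Why: Oxoammonium (TEMPO) oxidation takes the primary hydroxyl in preference to the secondary one, and the β-hydroxy aldehyde is masked at once as its dimethyl acetal so that it cannot epimerise, eliminate or form lactols in the following steps.

**Step 5**
Reactants: 8 (2S,3R)-3-(cyclopent-3-en-1-yl)-4,4-dimethoxybutan-2-ol
Product: 10 methyl 2-[(2S,3R,4S)-3-(dimethoxymethyl)-2-methyl-6-oxooxan-4-yl]acetate, via hydroxy diester 9 (not isolated)
Conditions: O3, NaOH (2.5 M in MeOH), CH2Cl2, −78 °C; then CSA (cat.), toluene, 60 °C, slow removal of MeOH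
Reagents that add atoms: ozone, [O-][O+]=O; methanol, CO
Why: Ozonolysis in methanolic NaOH turns both alkene carbons into methyl esters, and acid-catalysed lactonisation by the C2 hydroxyl then chooses between the two diastereotopic arms under ester-exchange equilibration through 9, the lactone with methyl, acetal and acetate arm all equatorial being favoured, which sets C4 (4S in 10, the 4R centre of the target).

**Step 6**
Reactants: 10 methyl 2-[(2S,3R,4S)-3-(dimethoxymethyl)-2-methyl-6-oxooxan-4-yl]acetate
Product: 11 methyl 2-[(2S,3R,4R,5Z)-3-(dimethoxymethyl)-5-(hydroxymethylidene)-2-methyl-6-oxooxan-4-yl]acetate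
Conditions: LDA (1.1 equiv), THF, −78 °C; HCO2Et, −78 → 0 °C; cold 0.5 M HCl to pH 4
Reagents that add atoms: ethyl formate, CCOC=O
Why: Crossed Claisen condensation (C-formylation) of the kinetic lactone enolate, which forms selectively because the lactone α-CH2 is several pKa units more acidic than the α-CH2 of the acyclic methyl ester.

**Step 7**
Reactants: 11 methyl 2-[(2S,3R,4R,5Z)-3-(dimethoxymethyl)-5-(hydroxymethylidene)-2-methyl-6-oxooxan-4-yl]acetate
Product: 12 methyl (2S,3R,4R)-3-(dimethoxymethyl)-4-(2-methoxy-2-oxoethyl)-2-methyl-3,4-dihydro-2H-pyran-5-carboxylate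
Conditions: HCl (1.25 M in MeOH), 0 → 45 °C
Reagents that add atoms: methanol, CO
Why: Acyl-lactone rearrangement, in which acid methanolysis opens the α-formyl lactone to the methyl ester and the freed C2 hydroxyl closes on the formyl carbon with loss of water to give the 3,4-dihydro-2H-pyran-5-carboxylate (a vinylogous carbonate) as the thermodynamic sink, the acetal being retained in methanol and no stereocentre being touched.

**Step 8**
Reactants: 12 methyl (2S,3R,4R)-3-(dimethoxymethyl)-4-(2-methoxy-2-oxoethyl)-2-methyl-3,4-dihydro-2H-pyran-5-carboxylate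
Product: 13 2-[(2S,3R,4R)-3-(dimethoxymethyl)-5-(methoxycarbonyl)-2-methyl-3,4-dihydro-2H-pyran-4-yl]acetic acid
Conditions: LiOH (1.1 equiv), THF/H2O 3:1, 0 °C; then 0.5 M HCl to pH 4
Reagents that add atoms: lithium hydroxide, [Li+].[OH-]
Why: Chemoselective saponification, the saturated methyl ester being hydrolysed far faster than the C5 ester, whose carbonyl is deactivated as a vinylogous carbonate by the ring oxygen.

**Step 9**
Reactants: 13 2-[(2S,3R,4R)-3-(dimethoxymethyl)-5-(methoxycarbonyl)-2-methyl-3,4-dihydro-2H-pyran-4-yl]acetic acid; 14 tert-butyl bromoacetate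
Product: 15 methyl (2S,3R,4R)-4-{2-[2-(tert-butoxy)-2-oxoethoxy]-2-oxoethyl}-3-(dimethoxymethyl)-2-methyl-3,4-dihydro-2H-pyran-5-carboxylate
Conditions: K2CO3, DMF, rt
Reagents that add atoms: none
Why: SN2 O-alkylation of the potassium carboxylate by the α-bromo ester installs the carboxymethyl ester whose CH2 becomes the oxygen-bound carbon of the key bond.

**Step 10**
Reactants: 15 methyl (2S,3R,4R)-4-{2-[2-(tert-butoxy)-2-oxoethoxy]-2-oxoethyl}-3-(dimethoxymethyl)-2-methyl-3,4-dihydro-2H-pyran-5-carboxylate
Product: 16 2-({2-[(2S,3R,4R)-3-formyl-5-(methoxycarbonyl)-2-methyl-3,4-dihydro-2H-pyran-4-yl]acetyl}oxy)acetic acid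
Conditions: TFA/CH2Cl2/H2O 10:10:1, 0 °C → rt
Reagents that add atoms: water, O
Why: Acidolysis of the tert-butyl ester (loss of isobutene) and hydrolysis of the dimethyl acetal occur in one pot, while the vinylogous carbonate and the acyloxyacetate link should be stable to aqueous TFA and C3 stays trans to both neighbours.

**Step 11**
Reactants: 17 3,4-dihydroxybenzyl alcohol; 18 sodium 4-methylbenzenesulfinate
Product: 19 4-[(4-methylbenzenesulfonyl)methyl]benzene-1,2-diol
Conditions: HCO2H/H2O 1:1, rt
Reagents that add atoms: none
Why: SN1-type substitution, in which the 4-hydroxybenzylic alcohol ionises in aqueous formic acid to the protonated quinone methide and is captured at sulfur by the sulfinate to give a bench-stable sulfone.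

**Step 12**
Reactants: 16 2-({2-[(2S,3R,4R)-3-formyl-5-(methoxycarbonyl)-2-methyl-3,4-dihydro-2H-pyran-4-yl]acetyl}oxy)acetic acid; 19 4-[(4-methylbenzenesulfonyl)methyl]benzene-1,2-diol (1.5 equiv)
Product: 21 methyl (2S,3R,4R)-4-{2-[2-(3,4-dihydroxyphenyl)ethoxy]-2-oxoethyl}-3-formyl-2-methyl-3,4-dihydro-2H-pyran-5-carboxylate, via quinone methide 20 (not isolated)
Conditions: [Ir(dF(CF3)ppy)2(5,5′-dCF3bpy)]PF6 (2 mol%), Cs2CO3 (0.6 equiv), degassed MeCN, 450 nm LEDs, rt; dilute HCl/ascorbic acid work-up
Reagents that add atoms: none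
Why: Proposed new method: Caesium carbonate converts 16 into its carboxylate and a small part of 19 into the 4-phenolate, which expels p-toluenesulfinate (1,6-elimination) to give 20 at low stationary concentration; the excited iridium(III) complex oxidises the carboxylate, CO2 is lost, the nucleophilic acyloxymethyl radical adds to the exocyclic CH2 of 20 and so restores the arene, and the 2-hydroxyphenoxyl radical takes the electron back from iridium(II) to give the phenolate of 21, which deprotonates the next molecule of 19. The closest known reaction types are the photoredox decarboxylative radical 1,6-addition (Giese type) of α-oxygenated carboxylic acids to isolable δ-aryl p-quinone methides and the base-induced release of quinone methides from (arylsulfonylmethyl)phenols; their union on a transient δ-unsubstituted quinone methide with an acyloxymethyl radical has not been shown. No ring is closed by cyclisation and no stereocentre is formed: the cyclohexadienone ring of 20 becomes the catechol ring by aromatisation, and C2, C3 and C4 of the dihydropyran are spectators whose trans,trans arrangement is the thermodynamic one, so that enolisation at the formyl-bearing C3 in the weakly basic medium should not erode it. The selectivities needed are these: only the 4-OH can form a quinone methide because it alone is para to the CH2Ts group; the carbon radical attacks the unhindered methylene terminus and not oxygen or a ring carbon; sulfinate and carboxylate add to 20 reversibly and so buffer it, while the substoichiometric base keeps phenolate, the nucleophile that would start oligomerisation, scarce; and the reduced photocatalyst is too weak a reductant to reduce 20 itself. The ester tether keeps the radical from cyclising onto the vinylogous carbonate or the aldehyde of its own molecule.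

**Compound list**

1 | 2-(cyclopent-3-en-1-yl)acetic acid | OC(=O)CC1CC=CC1 | starting material
2 | (R)-4-benzyloxazolidin-2-one | O=C1N[C@H](Cc2ccccc2)CO1 | starting material
3 | (R)-4-benzyl-3-[2-(cyclopent-3-en-1-yl)acetyl]oxazolidin-2-one | O=C(CC1CC=CC1)N1[C@H](Cc2ccccc2)COC1=O | intermediate
4 | acetaldehyde | CC=O | starting material
5 | (R)-4-benzyl-3-[(2R,3S)-2-(cyclopent-3-en-1-yl)-3-hydroxybutanoyl]oxazolidin-2-one | C[C@H](O)[C@@H](C1CC=CC1)C(=O)N1[C@H](Cc2ccccc2)COC1=O | intermediate
6 | (2S,3S)-2-(cyclopent-3-en-1-yl)butane-1,3-diol | C[C@H](O)[C@@H](C1CC=CC1)CO | intermediate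
7 | (2R,3S)-2-(cyclopent-3-en-1-yl)-3-hydroxybutanal | C[C@H](O)[C@@H](C1CC=CC1)C=O | intermediate
8 | (2S,3R)-3-(cyclopent-3-en-1-yl)-4,4-dimethoxybutan-2-ol | C[C@H](O)[C@@H](C1CC=CC1)C(OC)OC | intermediate
9 | dimethyl 3-[(2R,3S)-3-hydroxy-1,1-dimethoxybutan-2-yl]pentanedioate | C[C@H](O)[C@@H](C(CC(=O)OC)CC(=O)OC)C(OC)OC | intermediate
10 | methyl 2-[(2S,3R,4S)-3-(dimethoxymethyl)-2-methyl-6-oxooxan-4-yl]acetate | O=C1O[C@@H](C)[C@H](C(OC)OC)[C@@H](CC(=O)OC)C1 | intermediate
11 | methyl 2-[(2S,3R,4R,5Z)-3-(dimethoxymethyl)-5-(hydroxymethylidene)-2-methyl-6-oxooxan-4-yl]acetate (enol form of the α-formyl lactone) | O=C1O[C@@H](C)[C@H](C(OC)OC)[C@@H](CC(=O)OC)/C1=C/O | intermediate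
12 | methyl (2S,3R,4R)-3-(dimethoxymethyl)-4-(2-methoxy-2-oxoethyl)-2-methyl-3,4-dihydro-2H-pyran-5-carboxylate | COC(=O)C1=CO[C@@H](C)[C@H](C(OC)OC)[C@H]1CC(=O)OC | intermediate
13 | 2-[(2S,3R,4R)-3-(dimethoxymethyl)-5-(methoxycarbonyl)-2-methyl-3,4-dihydro-2H-pyran-4-yl]acetic acid | COC(=O)C1=CO[C@@H](C)[C@H](C(OC)OC)[C@H]1CC(=O)O | intermediate
14 | tert-butyl bromoacetate | CC(C)(C)OC(=O)CBr | starting material
15 | methyl (2S,3R,4R)-4-{2-[2-(tert-butoxy)-2-oxoethoxy]-2-oxoethyl}-3-(dimethoxymethyl)-2-methyl-3,4-dihydro-2H-pyran-5-carboxylate | COC(=O)C1=CO[C@@H](C)[C@H](C(OC)OC)[C@H]1CC(=O)OCC(=O)OC(C)(C)C | intermediate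
16 | 2-({2-[(2S,3R,4R)-3-formyl-5-(methoxycarbonyl)-2-methyl-3,4-dihydro-2H-pyran-4-yl]acetyl}oxy)acetic acid | COC(=O)C1=CO[C@@H](C)[C@H](C=O)[C@H]1CC(=O)OCC(=O)O | intermediate
17 | 3,4-dihydroxybenzyl alcohol | OCc1ccc(O)c(O)c1 | starting material
18 | sodium 4-methylbenzenesulfinate | Cc1ccc(cc1)S(=O)[O-].[Na+] | starting material
19 | 4-[(4-methylbenzenesulfonyl)methyl]benzene-1,2-diol | Cc1ccc(cc1)S(=O)(=O)Cc1ccc(O)c(O)c1 | intermediate
20 | 2-hydroxy-4-methylidenecyclohexa-2,5-dien-1-one (p-quinone methide) | C=C1C=CC(=O)C(O)=C1 | intermediate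
21 | methyl (2S,3R,4R)-4-{2-[2-(3,4-dihydroxyphenyl)ethoxy]-2-oxoethyl}-3-formyl-2-methyl-3,4-dihydro-2H-pyran-5-carboxylate | COC(=O)C1=CO[C@@H](C)[C@H](C=O)[C@H]1CC(=O)OCCc1ccc(O)c(O)c1 | target

**Count**

Total step count: 12. Longest linear sequence: 11 steps (steps 1–10 and 12); step 11 is the one-step side branch.

**Steps most likely to fail**

Step 12 (Proposed new method). The transient quinone methide may be consumed by phenolate C-alkylation and oligomerisation faster than by the radical. Phenolate and sulfinate may also quench the excited catalyst unproductively, so that radical formation stalls. The fallback uses known chemistry and forms the ester C–O bond instead; it sets out from 13 and comes back to the route at 21. Acid 13 is esterified with commercial 2-(3,4-dihydroxyphenyl)ethanol under Mitsunobu conditions (PPh3, DIAD, THF, 0 °C). The carboxylic acid is the only pronucleophile acidic enough, so the primary alcohol is acylated and the phenols are left. This should give the acetal ester methyl (2S,3R,4R)-4-{2-[2-(3,4-dihydroxyphenyl)ethoxy]-2-oxoethyl}-3-(dimethoxymethyl)-2-methyl-3,4-dihydro-2H-pyran-5-carboxylate F1. TFA/CH2Cl2/H2O then hydrolyses the acetal to 21.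

Step 5. Discrimination between the two diastereotopic ester arms in the lactonisation may be poor, because an axial substituent costs little in a δ-lactone half-chair; over-oxidation by ozone in the basic medium is a second risk. The fallback sets out from 8 and comes back at 10. Reductive ozonolysis (O3, CH2Cl2/MeOH, −78 °C; Me2S) should give the lactol aldehyde 2-[(2S,3R,4S)-3-(dimethoxymethyl)-6-hydroxy-2-methyloxan-4-yl]acetaldehyde F2. Here the choice between the arms is made by ring–chain tautomerism of a saturated oxane, where an axial arm pays the full 1,3-diaxial penalty. PDC in DMF oxidises lactol and aldehyde together to the lactone acid 2-[(2S,3R,4S)-3-(dimethoxymethyl)-2-methyl-6-oxooxan-4-yl]acetic acid F3, and TMSCHN2 (MeOH/toluene) gives 10.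

Step 6. The acyclic ester arm may be enolised and formylated in competition, or bis-formylation may occur. The fallback sets out from 10 and comes back at 12. Condensation with tert-butoxybis(dimethylamino)methane (toluene, 90 °C) proceeds under neutral conditions and only at the more acidic lactone α-CH2. It should give the enaminone lactone methyl 2-[(2S,3R,4R)-3-(dimethoxymethyl)-5-[(dimethylamino)methylidene]-2-methyl-6-oxooxan-4-yl]acetate F4 (enamine geometry left open). Methanolic HCl, as in step 7, converts it into 12 with loss of dimethylamine.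

**Further compounds**

F1 | step 12 | methyl (2S,3R,4R)-4-{2-[2-(3,4-dihydroxyphenyl)ethoxy]-2-oxoethyl}-3-(dimethoxymethyl)-2-methyl-3,4-dihydro-2H-pyran-5-carboxylate | COC(=O)C1=CO[C@@H](C)[C@H](C(OC)OC)[C@H]1CC(=O)OCCc1ccc(O)c(O)c1
F2 | step 5 | 2-[(2S,3R,4S)-3-(dimethoxymethyl)-6-hydroxy-2-methyloxan-4-yl]acetaldehyde | OC1O[C@@H](C)[C@H](C(OC)OC)[C@@H](CC=O)C1
F3 | step 5 | 2-[(2S,3R,4S)-3-(dimethoxymethyl)-2-methyl-6-oxooxan-4-yl]acetic acid | O=C1O[C@@H](C)[C@H](C(OC)OC)[C@@H](CC(=O)O)C1
F4 | step 6 | methyl 2-[(2S,3R,4R)-3-(dimethoxymethyl)-5-[(dimethylamino)methylidene]-2-methyl-6-oxooxan-4-yl]acetate | O=C1O[C@@H](C)[C@H](C(OC)OC)[C@@H](CC(=O)OC)C1=CN(C)C
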